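**Assumptions.** (−)-Genipin (1) is commercially available. Its C9 and C5 configurations are the natural iridoid ones (7aS, 4aS), and C9 matches the target. C1 of genipin and of the silyl acetals is an epimerising anomeric centre, so it is left unspecified until Step 10.

## Retrosynthetic overview
1. The C5=C6 bond is installed last by DDQ dehydrogenation of the 5,6-dihydro (monoene-type) acylal. C5–H is activated by the enol ether, and this avoids any cyclopentadiene intermediate.
2. The C1 acylal comes from the lactol (TBS acetal → HF → isovaleryl chloride). The two primary alcohols (C10, C11) become acetates.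
3. The trans 7β-OiVal / 8α-OH / C10 unit comes from C7-selective opening of a 7α,8α-epoxy 10-ol with isovaleric acid. The α-epoxide comes from bromonium attack on the convex β-face, anti opening by water at C8, and closure.
4. The C11 CH2OH comes from DIBAL reduction of genipin's C11 ester while the epoxide is still in place.
5. Both rings and C9 come pre-formed from genipin, so no ring is constructed. C5 is destroyed in the last step, and C7 and C8 are built in Steps 4–7.

## Route

**Step 1**
Reactants: 1, (−)-genipin
Product: 2, 10-O-acetylgenipin
Conditions: Ac2O (1.05 equiv), pyridine, CH2Cl2, −10 °C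
Reagents that add atoms: acetic anhydride, CC(=O)OC(C)=O
Why: The unhindered primary allylic OH acylates much faster than the hemiacetal OH (chemoselective acetylation), which masks C10 so the next silylation reaches only the lactol; no stereocentre is changed.

**Step 2**
Reactants: 2
Product: 3, 1-O-TBS-10-O-acetylgenipin (C1 anomeric mixture)
Conditions: TBSCl, imidazole, DMF, 0 °C → rt
Reagents that add atoms: TBSCl, CC(C)(C)[Si](C)(C)Cl
Why: Silylation of the only free OH gives a base-stable, fluoride-labile anomeric protecting group; the anomer ratio is irrelevant because C1 is reset in Step 10.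

**Step 3**
Reactants: 3
Product: 4, 1-O-TBS-genipin
Conditions: K2CO3 (cat.), MeOH, 0 °C
Reagents that add atoms: none
Why: Methanolysis removes the primary acetate (the methyl ester only exchanges degenerately and the TBS acetal is base-stable), which frees C10–OH. This prevents acetoxy participation in the halonium step and provides the directing OH for Step 7.

**Step 4**
Reactants: 4
Product: 5, 7β-bromo-8α-hydroxy bromohydrin of 4
Conditions: NBS (1.1 equiv), THF/H2O 4:1, NaHCO3, 0 °C, dark
Reagents that add atoms: NBS, O=C1CCC(=O)N1Br; water, O
Why: Bromohydrin formation: Br+ adds to the convex β-face of the cis-fused bicycle (the pyran ring shields the α-face), and water opens the bromonium anti at tertiary C8 from the α-face. This sets 7β-Br and 8α-OH with C10 β, and the C11 ester keeps the C3=C4 enol ether electron-poor.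

**Step 5**
Reactants: 5
Product: 6, 7α,8α-epoxy-10-ol
Conditions: K2CO3, MeOH, 0 °C → rt
Reagents that add atoms: none
Why: Intramolecular Williamson closure of the trans bromohydrin: the 8α-alkoxide displaces 7β-Br with inversion to give the α-epoxide, which is the face that will end up as 8α-OH.

**Step 6**
Reactants: 6
Product: 7, epoxy diol (C11 CH2OH)
Conditions: DIBAL-H (5 equiv), CH2Cl2, −78 → −20 °C; Rochelle salt work-up
Reagents that add atoms: none
Why: DIBAL reduces the vinylogous-carbonate ester 1,2 to the allylic alcohol while the epoxide and TBS acetal survive at low temperature; no stereocentre is touched.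

**Step 7**
Reactants: 7
Product: 8, 7β-isovalerate (8α-OH, 10-OH, 11-OH)
Conditions: Ti(OiPr)4 (1.2 equiv), isovaleric acid (3 equiv), CH2Cl2, 0 °C → rt
Reagents that add atoms: isovaleric acid, CC(C)CC(=O)O
Why: Proposed new method: Ti-templated, C10-OH-directed SN2 opening of the 2,3-epoxy alcohol at the secondary C7 (C3 of the epoxy alcohol) by the carboxylate, entering from the open β-face with inversion, so the 7β-ester is trans to 8α-O. The closest known reaction is the Caron–Sharpless Ti(OiPr)4-mediated C3-selective opening of epoxy alcohols.

**Step 8**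
Reactants: 8
Product: 9, 10,11-diacetate
Conditions: Ac2O (2.3 equiv), pyridine, DMAP (5 mol%), CH2Cl2, 0 °C → rt
Reagents that add atoms: acetic anhydride, CC(=O)OC(C)=O
Why: Acetylation of the two primary alcohols; the tertiary 8-OH is left free because it is too hindered under these mild conditions.

**Step 9**
Reactants: 9
Product: 10, lactol (C1 epimeric mixture)
Conditions: HF·pyridine, pyridine/THF, 0 °C
Reagents that add atoms: none
Why: Fluoride cleaves the anomeric silyl ether selectively, and pyridine buffering protects the enol ether and the acetates.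

**Step 10**
Reactants: 10
Product: 11, 5,6-dihydro-10-acetoxyvaltrathydrin (monoene acylal)
Conditions: isovaleryl chloride (1.3 equiv), pyridine, DMAP (cat.), CH2Cl2, −20 → 0 °C
Reagents that add atoms: isovaleryl chloride, CC(C)CC(=O)Cl
Why: Acylation of the more nucleophilic lactol OH. C1 is set under anomeric control (ring-chain and oxocarbenium equilibration), favouring the natural 1β-OiVal cis to H9; the minor anomer is removed chromatographically, and the tertiary 8-OH is untouched.

**Step 11**
Reactants: 11
Product: 12, 10-acetoxyvaltrathydrin (target)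
Conditions: DDQ (1.3 equiv), 2,6-di-tert-butyl-4-methylpyridine (2 equiv), dry benzene, 25 → 50 °C, dark; filter off DDQH2
Reagents that add atoms: none
Why: Proposed new method: DDQ abstracts the doubly activated C5–H hydride, which is allylic to the enol ether, to give a vinylogous oxocarbenium O2⁺=C3–C4=C5. Loss of a C6 proton gives the conjugated dienol ether, C5 stereochemistry is destroyed, and C1, C7, C8 and C9 are unchanged. The closest known reactions are DDQ aromatisation of 4H-pyrans and 1,4-dihydropyridines and DDQ oxidation of allylic enol ethers.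

## Compound list
1 | (−)-genipin, methyl (4aS,7aS)-1-hydroxy-7-(hydroxymethyl)-1,4a,5,7a-tetrahydrocyclopenta[c]pyran-4-carboxylate | COC(=O)C1=CO[CH](O)[C@H]2[C@@H]1CC=C2CO | starting material
2 | 10-O-acetylgenipin | COC(=O)C1=CO[CH](O)[C@H]2[C@@H]1CC=C2COC(C)=O | intermediate
3 | 1-O-TBS-10-O-acetylgenipin | COC(=O)C1=CO[CH](O[Si](C)(C)C(C)(C)C)[C@H]2[C@@H]1CC=C2COC(C)=O | intermediate
4 | 1-O-TBS-genipin | COC(=O)C1=CO[CH](O[Si](C)(C)C(C)(C)C)[C@H]2[C@@H]1CC=C2CO | intermediate
5 | 7β-bromo-8α-hydroxy bromohydrin of 4 | COC(=O)C1=CO[CH](O[Si](C)(C)C(C)(C)C)[C@H]2[C@@H]1C[C@H](Br)[C@]2(O)CO | intermediate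
6 | 7α,8α-epoxy-10-ol | COC(=O)C1=CO[CH](O[Si](C)(C)C(C)(C)C)[C@H]2[C@@H]1C[C@H]3O[C@@]23CO | intermediate
7 | epoxy diol (C11 CH2OH) | OCC1=CO[CH](O[Si](C)(C)C(C)(C)C)[C@H]2[C@@H]1C[C@H]3O[C@@]23CO | intermediate
8 | 7β-isovalerate, 8α-OH, 10,11-diol | OCC1=CO[CH](O[Si](C)(C)C(C)(C)C)[C@H]2[C@@H]1C[C@H](OC(=O)CC(C)C)[C@]2(O)CO | intermediate
9 | 10,11-diacetate | CC(=O)OCC1=CO[CH](O[Si](C)(C)C(C)(C)C)[C@H]2[C@@H]1C[C@H](OC(=O)CC(C)C)[C@]2(O)COC(C)=O | intermediate
10 | lactol | CC(=O)OCC1=CO[CH](O)[C@H]2[C@@H]1C[C@H](OC(=O)CC(C)C)[C@]2(O)COC(C)=O | intermediate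
11 | 5,6-dihydro-10-acetoxyvaltrathydrin | CC(=O)OCC1=CO[C@@H](OC(=O)CC(C)C)[C@H]2[C@@H]1C[C@H](OC(=O)CC(C)C)[C@]2(O)COC(C)=O | intermediate
12 | 10-acetoxyvaltrathydrin | CC(=O)OCC1=CO[C@@H](OC(=O)CC(C)C)[C@H]2C1=C[C@H](OC(=O)CC(C)C)[C@]2(O)COC(C)=O | target

**Total steps:** 11. **Longest linear sequence:** 11 (from 1).

## Three steps most likely to fail
1. **Step 11 (DDQ dehydrogenation).** The cation may lose C9–H instead of C6–H, or C7–OiVal may ionise under the acidic byproducts.
   Fallback (different approach): carry a C6-oxygenated (aucubin-type, 6-hydroxy) iridoid through the same sequence and form C5=C6 by Burgess-type dehydration.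
2. **Step 7 (Ti-mediated opening by isovaleric acid).** The C11 allylic alcohol or the TBS acetal may not survive the Lewis-acidic conditions.
   Fallback (different approach): hydrolyse the epoxide to the trans-7,8-diol, then acylate the secondary 7-OH selectively over the tertiary 8-OH with isovaleryl chloride.
3. **Step 4 (bromohydrin).** NBS may brominate the push-pull enol ether, or facial selectivity may erode.
   Fallback (different approach): Sharpless asymmetric epoxidation of 4 with Ti(OiPr)4, D-(−)-DET and TBHP, where reagent control gives the 7α,8α-epoxide directly, replacing Steps 4–5.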